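E, the first kind of end group, is the account here: charge it, then follow each mole. It links with Q to give G, and Z, one-sided, can cap it.

in all of them: E 28 mM
- red: Q 28 mM; Z 3.5 mM; run made earlier
- green: Q 28 mM; Z 13 mM; run made earlier
- delta: Q 28.0 mM; Z 3.00 mM; time 40 min
- zeta: Q 28.0 mM; Z 6.00 mM; time 40 min
- epsilon: Q 28.0 mM; Z 12.0 mM; time 40 min

| run | time / min | G / % | E / % |
|---|---|---|---|
| red | 4.00 | 69.1 | 17.9 |
| red | 8.00 | 68.4 | 19.5 |
| red | 12.0 | 67.2 | 20.7 |
| red | 15.0 | 66.5 | 19.8 |
| red | 20.0 | 67.6 | 20.4 |
| green | 2.00 | 47.5 | 6.9 |
| green | 5.00 | 46.1 | 6.4 |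
| green | 10.0 | 46.9 | 7.4 |
| green | 15.0 | 44.4 | 11.3 |
| green | 20.0 | 45.1 | 11.5 |

(each reading ± 1 percentage point)

- amount of G at the end, in percent of the E charged for delta, zeta, epsilon, in this order
- how that number moves from the first to the last of them (falls all the way / hardly changes / rises, then falls / falls, then rises / rises all the way)

- "hardly changes" means that all values lie within two and a half points (for a concentration: within two and a half percent of the largest)

**First entry.** Enter what Z takes. The red run's G and E fall short of the charge by 13.0% at 4.00 min, against a Z charge of 12.5% of E. The green run's shortfall is 45.6% at 2.00 min, against 46.4%. Book Z as taking E one for one, and early.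

**Second entry.** Split the rest between G and free E. Divide the linking rate by the unlinking rate: at balance the two are equal, time drops out, and one number remains, the balance quotient (reaction quotient), G over free E times free Q. Taking free Q as its charge minus G, the first readings give 0.446 mM⁻¹ in red and 0.468 mM⁻¹ in green. Carry their mean, 0.457 mM⁻¹.

**Third entry.** The last readings give less: 0.365 mM⁻¹ in red and 0.255 mM⁻¹ in green. So book a slow leak of Q. Holding the quotient at 0.457 mM⁻¹, red lacks 1.82 mM of Q at 20.0 min. Let that run steadily to 40 min, twice as long, and book 3.64 mM against delta, zeta and epsilon alike, a rough figure taken from red.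

**Books closed.** My row is 65.5%, 60.6%, 47.7%, falling.

**The forecast.** It gives 68%, 62%, 48%, falls all the way, with a quotient of 0.35 per mM, holding that “The remaining E and Q then sit in a reversible equilibrium, E + Q ⇌ G, reached within minutes”. For delta, mine lies lower.

**The flask.** G stands at 65.8%, 59.4%, 44.9%: falls all the way, and the forecast is right within its margin.

    E + Q ⇌ G (K = 450 L mol⁻¹, k = 360 L mol⁻¹ min⁻¹)
    E + Z → D (k = 1700 L mol⁻¹ min⁻¹)
    2 Q → L (k = 0.810 L mol⁻¹ min⁻¹)

In delta at 40.0 min, L stands at 1.69 mM. The forecast's figure for delta lies within its margin at that time; at 400 min, G in delta lies 20 percentage points below that figure. Put the quotient to that later delta state: E at 41.2% of its charge and Q at 9.27% of its own reckon to G of 48.9% of the E charged, and the flask holds 48.1%.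

All runs were generated by integration on assumed constants; noise was put on by code.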